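**Retrosynthetic overview**
1. Target 23 ⇐ 22 by one BCl3 dealkylation (MOM ether and the methyl ether ortho to CHO); the dimethylpyran ring D of 22 is closed last, from aryl 1,1-dimethylpropargyl ether 21.
2. Ring C of 21 ⇐ Mitsunobu closure of the O1–C2 bond in phenol–alcohol 20.
3. C3 stereocentre and C3–aryl bond of 20 ⇐ enantioselective 1,2-aryl shift on (E)-1,3-diarylpropene 18 mediated by a chiral trivalent-iodine reagent, with NaBH4 interception.
4. 18 ⇐ ortho-formylation of phenol 17 ⇐ allyl–aryl coupling of metalated ring A ether 5 with ring B allylic acetate 13.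
5. Rings A and B both come from resorcinol 1 (third ring A oxygen by C–H borylation/oxidation; ring B aldehyde by Vilsmeier–Haack), plus 3-chloro-3-methylbut-1-yne 9 and vinylmagnesium bromide 11.

Assumption: the (R,R)-lactate iodane of step 10 (a known type of stoichiometric reagent, its iodoarene recoverable) is taken to give the (R)-product; if the first run shows the opposite sense, its (S,S)-enantiomer is used and nothing else changes.

**Step 1**
Reactants: 1 resorcinol
Product: 2 1,3-dimethoxybenzene
Conditions: MeI, K2CO3, acetone, reflux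
Reagents that add atoms: iodomethane, CI
Why: Williamson O-methylation of both phenols; no stereocentre is involved.

**Step 2**
Reactants: 2 1,3-dimethoxybenzene
Product: 4 3,5-dimethoxyphenol, via aryl pinacol boronate 3 (not isolated)
Conditions: [Ir(OMe)(cod)]2 (1.5 mol%), dtbpy (3 mol%), B2pin2, THF, 80 °C; then aq. NaOH, 30% H2O2, 0 °C → rt
Reagents that add atoms: hydrogen peroxide, OO
Why: iridium-catalysed arene C–H borylation is sterically controlled and takes the only C–H not flanked by a substituent (C5), and alkaline peroxide then oxidises C–B to C–OH (Hartwig–Miyaura borylation/oxidation).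

**Step 3**
Reactants: 4 3,5-dimethoxyphenol
Product: 5 2-(3,5-dimethoxyphenoxy)tetrahydro-2H-pyran (racemic acetal)
Conditions: 3,4-dihydro-2H-pyran, PPTS (cat.), CH2Cl2, rt
Reagents that add atoms: 3,4-dihydro-2H-pyran, C1=COCCC1
Why: acid-catalysed tetrahydropyranylation gives an acetal ether that masks the phenol and later directs ortho-lithiation.

**Step 4**
Reactants: 1 resorcinol
Product: 7 2,4-dihydroxybenzaldehyde, via iminium chloride 6 (not isolated)
Conditions: POCl3, DMF, MeCN, −15 °C → rt; then H2O, 50 °C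
Reagents that add atoms: N,N-dimethylformamide, CN(C)C=O; water, O
Why: Vilsmeier–Haack formylation at the most nucleophilic and least hindered resorcinol carbon (C4), followed by hydrolysis of the iminium salt.

**Step 5**
Reactants: 7 2,4-dihydroxybenzaldehyde
Product: 8 2-hydroxy-4-(methoxymethoxy)benzaldehyde
Conditions: MOMCl, K2CO3, acetone, 0 °C → rt
Reagents that add atoms: chloromethyl methyl ether, COCCl
Why: the 2-OH is hydrogen-bonded to the aldehyde, so only the free, more acidic 4-OH is alkylated (selective Williamson protection).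

**Step 6**
Reactants: 8 2-hydroxy-4-(methoxymethoxy)benzaldehyde; 9 3-chloro-3-methylbut-1-yne
Product: 10 4-(methoxymethoxy)-2-[(2-methylbut-3-yn-2-yl)oxy]benzaldehyde
Conditions: DBU, CuCl2·2H2O (1 mol%), MeCN, 0 °C → rt
Reagents that add atoms: none
Why: copper-catalysed propargylic etherification of a hindered, chelated phenol with a tertiary propargyl chloride, which proceeds through a copper acetylide-derived electrophile rather than E2 elimination.

**Step 7**
Reactants: 10 4-(methoxymethoxy)-2-[(2-methylbut-3-yn-2-yl)oxy]benzaldehyde; 11 vinylmagnesium bromide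
Product: 13 1-[4-(methoxymethoxy)-2-[(2-methylbut-3-yn-2-yl)oxy]phenyl]prop-2-en-1-yl acetate (racemic; used crude), via magnesium alkoxide 12 (not isolated)
Conditions: THF, −78 °C; then Ac2O, −78 → 0 °C
Reagents that add atoms: acetic anhydride, CC(=O)OC(C)=O
Why: Grignard 1,2-addition to the aldehyde (faster than alkyne deprotonation at −78 °C) and in situ O-acetylation of the alkoxide; the racemic carbinol centre is erased in step 8.

**Step 8**
Reactants: 5 2-(3,5-dimethoxyphenoxy)tetrahydro-2H-pyran; 13 1-[4-(methoxymethoxy)-2-[(2-methylbut-3-yn-2-yl)oxy]phenyl]prop-2-en-1-yl acetate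
Product: 17 2-[(2E)-3-[4-(methoxymethoxy)-2-[(2-methylbut-3-yn-2-yl)oxy]phenyl]prop-2-en-1-yl]-3,5-dimethoxyphenol, via aryllithium 14 (not isolated), via arylzinc chloride 15 (not isolated), via THP-protected diarylpropene 16 (not isolated)
Conditions: n-BuLi, THF, 0 °C; ZnCl2, 0 °C; 13, Pd(PPh3)4 (5 mol%), rt; then MeOH, TsOH·H2O, 0 °C → rt
Reagents that add atoms: none
Why: directed ortho-metalation between the OTHP and OMe groups, transmetalation to zinc and Negishi-type allyl–aryl coupling through an η3-allyl complex of palladium that couples at its unsubstituted terminus to give the conjugated E-alkene; brief acid methanolysis then removes the THP group while the aryl MOM ether survives.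

**Step 9**
Reactants: 17 2-[(2E)-3-[4-(methoxymethoxy)-2-[(2-methylbut-3-yn-2-yl)oxy]phenyl]prop-2-en-1-yl]-3,5-dimethoxyphenol
Product: 18 2-hydroxy-4,6-dimethoxy-3-[(2E)-3-[4-(methoxymethoxy)-2-[(2-methylbut-3-yn-2-yl)oxy]phenyl]prop-2-en-1-yl]benzaldehyde
Conditions: MgCl2, Et3N, (CH2O)n, THF, 65 °C
Reagents that add atoms: paraformaldehyde (formaldehyde), C=O
Why: Casnati–Skattebøl ortho-formylation through the magnesium phenoxide is ortho-specific, and only one ortho position is free, so the aldehyde lands unambiguously at the future C8; it also deactivates ring A and chelates the phenol before the oxidation in step 10.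

**Step 10**
Reactants: 18 2-hydroxy-4,6-dimethoxy-3-[(2E)-3-[4-(methoxymethoxy)-2-[(2-methylbut-3-yn-2-yl)oxy]phenyl]prop-2-en-1-yl]benzaldehyde
Product: 20 2-hydroxy-3-[(2R)-3-hydroxy-2-[4-(methoxymethoxy)-2-[(2-methylbut-3-yn-2-yl)oxy]phenyl]propyl]-4,6-dimethoxybenzaldehyde, via α-aryl aldehyde 19 (not isolated)
Conditions: dimethyl (2R,2'R)-2,2'-{[2-(diacetoxy-λ3-iodanyl)-1,3-phenylene]bis(oxy)}dipropanoate (1.2 equiv), TsOH·H2O (1.3 equiv), H2O (3 equiv), CH2Cl2/CF3CH2OH 10:1, −78 → −50 °C; then NaBH4, EtOH, −78 → −30 °C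
Reagents that add atoms: water, O
Why: Proposed new method: enantioselective oxidative 1,2-aryl migration of a free-phenol (E)-1,3-diarylpropene with a chiral lactate-derived aryl-λ3-iodane, in which the electrophilic trivalent iodine adds to one face of the alkene at the non-benzylic carbon, water (or the ortho-phenol) adds anti at the benzylic carbon, and the electron-rich 2,4-dialkoxyphenyl ring displaces the iodoarene from the back side through a phenonium ion that collapses to the α-aryl aldehyde (or its lactol), so the C3 stereocentre is set by reagent-controlled face selection followed by an invertive aryl shift, and cold NaBH4 traps this labile aldehyde before it enolises while leaving the chelated, electron-rich aryl aldehyde untouched; the closest known reaction type is the Koser-type trivalent-iodine oxidative rearrangement of aryl alkenes to α-aryl carbonyl compounds and its enantioselective lactate-iodane variants on 1,1-disubstituted alkenes.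

**Step 11**
Reactants: 20 2-hydroxy-3-[(2R)-3-hydroxy-2-[4-(methoxymethoxy)-2-[(2-methylbut-3-yn-2-yl)oxy]phenyl]propyl]-4,6-dimethoxybenzaldehyde
Product: 21 (3R)-5,7-dimethoxy-3-[4-(methoxymethoxy)-2-[(2-methylbut-3-yn-2-yl)oxy]phenyl]-3,4-dihydro-2H-chromene-8-carbaldehyde
Conditions: PPh3, DIAD, THF, 0 °C → rt
Reagents that add atoms: none
Why: intramolecular Mitsunobu etherification, in which the acidic chelated phenol displaces the activated primary alcohol (SN2 at C2) to close ring C without touching the C3 stereocentre.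

**Step 12**
Reactants: 21 (3R)-5,7-dimethoxy-3-[4-(methoxymethoxy)-2-[(2-methylbut-3-yn-2-yl)oxy]phenyl]-3,4-dihydro-2H-chromene-8-carbaldehyde
Product: 22 (3R)-5,7-dimethoxy-3-[5-(methoxymethoxy)-2,2-dimethyl-2H-chromen-8-yl]-3,4-dihydro-2H-chromene-8-carbaldehyde
Conditions: PhNEt2, 180 °C
Reagents that add atoms: none
Why: aromatic propargyl Claisen rearrangement to the only free ortho carbon, then 1,5-hydrogen shift and oxa-6π electrocyclisation give the 2,2-dimethyl-2H-chromene; it is placed after step 10 so that no second styrenic alkene competes for the iodane, and the stereocentre is not involved.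

**Step 13**
Reactants: 22 (3R)-5,7-dimethoxy-3-[5-(methoxymethoxy)-2,2-dimethyl-2H-chromen-8-yl]-3,4-dihydro-2H-chromene-8-carbaldehyde
Product: 23 (3R)-7-hydroxy-3-(5-hydroxy-2,2-dimethyl-2H-chromen-8-yl)-5-methoxy-3,4-dihydro-2H-chromene-8-carbaldehyde (target)
Conditions: BCl3, CH2Cl2, −78 → 0 °C
Reagents that add atoms: none
Why: BCl3 cleaves the MOM acetal and, by chelation to the ortho formyl group, only the 7-methyl ether (the 5-OMe para to CHO stays), with low temperature chosen to spare the chromene; chelation-controlled Lewis-acid dealkylation.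

**Compound list**
1 | resorcinol | Oc1cccc(O)c1 | starting material
2 | 1,3-dimethoxybenzene | COc1cccc(OC)c1 | intermediate
3 | 2-(3,5-dimethoxyphenyl)-4,4,5,5-tetramethyl-1,3,2-dioxaborolane | COc1cc(OC)cc(B2OC(C)(C)C(C)(C)O2)c1 | intermediate
4 | 3,5-dimethoxyphenol | COc1cc(O)cc(OC)c1 | intermediate
5 | 2-(3,5-dimethoxyphenoxy)tetrahydro-2H-pyran (racemic) | COc1cc(OC)cc(OC2CCCCO2)c1 | intermediate
6 | (2,4-dihydroxyphenyl)methylidene-dimethyliminium chloride | C[N+](C)=Cc1ccc(O)cc1O.[Cl-] | intermediate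
7 | 2,4-dihydroxybenzaldehyde | O=Cc1ccc(O)cc1O | intermediate
8 | 2-hydroxy-4-(methoxymethoxy)benzaldehyde | COCOc1ccc(C=O)c(O)c1 | intermediate
9 | 3-chloro-3-methylbut-1-yne | CC(C)(Cl)C#C | starting material
10 | 4-(methoxymethoxy)-2-[(2-methylbut-3-yn-2-yl)oxy]benzaldehyde | COCOc1ccc(C=O)c(OC(C)(C)C#C)c1 | intermediate
11 | vinylmagnesium bromide | C=C[Mg]Br | starting material
12 | bromomagnesium 1-[4-(methoxymethoxy)-2-[(2-methylbut-3-yn-2-yl)oxy]phenyl]prop-2-en-1-olate (racemic) | C=CC(O[Mg]Br)c1ccc(OCOC)cc1OC(C)(C)C#C | intermediate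
13 | 1-[4-(methoxymethoxy)-2-[(2-methylbut-3-yn-2-yl)oxy]phenyl]prop-2-en-1-yl acetate (racemic) | C=CC(OC(C)=O)c1ccc(OCOC)cc1OC(C)(C)C#C | intermediate
14 | [2,4-dimethoxy-6-(tetrahydro-2H-pyran-2-yloxy)phenyl]lithium | [Li]c1c(OC)cc(OC)cc1OC1CCCCO1 | intermediate
15 | chloro[2,4-dimethoxy-6-(tetrahydro-2H-pyran-2-yloxy)phenyl]zinc | Cl[Zn]c1c(OC)cc(OC)cc1OC1CCCCO1 | intermediate
16 | 2-[2-[(2E)-3-[4-(methoxymethoxy)-2-[(2-methylbut-3-yn-2-yl)oxy]phenyl]prop-2-en-1-yl]-3,5-dimethoxyphenoxy]tetrahydro-2H-pyran | COc1cc(OC)c(C/C=C/c2ccc(OCOC)cc2OC(C)(C)C#C)c(OC2CCCCO2)c1 | intermediate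
17 | 2-[(2E)-3-[4-(methoxymethoxy)-2-[(2-methylbut-3-yn-2-yl)oxy]phenyl]prop-2-en-1-yl]-3,5-dimethoxyphenol | COc1cc(OC)c(C/C=C/c2ccc(OCOC)cc2OC(C)(C)C#C)c(O)c1 | intermediate
18 | 2-hydroxy-4,6-dimethoxy-3-[(2E)-3-[4-(methoxymethoxy)-2-[(2-methylbut-3-yn-2-yl)oxy]phenyl]prop-2-en-1-yl]benzaldehyde | COc1cc(OC)c(C=O)c(O)c1C/C=C/c1ccc(OCOC)cc1OC(C)(C)C#C | intermediate
19 | (2R)-3-(3-formyl-2-hydroxy-4,6-dimethoxyphenyl)-2-[4-(methoxymethoxy)-2-[(2-methylbut-3-yn-2-yl)oxy]phenyl]propanal (in equilibrium with its lactol) | COc1cc(OC)c(C=O)c(O)c1C[C@H](c1ccc(OCOC)cc1OC(C)(C)C#C)C=O | intermediate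
20 | 2-hydroxy-3-[(2R)-3-hydroxy-2-[4-(methoxymethoxy)-2-[(2-methylbut-3-yn-2-yl)oxy]phenyl]propyl]-4,6-dimethoxybenzaldehyde | COc1cc(OC)c(C=O)c(O)c1C[C@H](c1ccc(OCOC)cc1OC(C)(C)C#C)CO | intermediate
21 | (3R)-5,7-dimethoxy-3-[4-(methoxymethoxy)-2-[(2-methylbut-3-yn-2-yl)oxy]phenyl]-3,4-dihydro-2H-chromene-8-carbaldehyde | COc1cc(OC)c(C=O)c2c1C[C@H](c1ccc(OCOC)cc1OC(C)(C)C#C)CO2 | intermediate
22 | (3R)-5,7-dimethoxy-3-[5-(methoxymethoxy)-2,2-dimethyl-2H-chromen-8-yl]-3,4-dihydro-2H-chromene-8-carbaldehyde | COc1cc(OC)c(C=O)c2c1C[C@H](c1ccc(OCOC)c3c1OC(C)(C)C=C3)CO2 | intermediate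
23 | (3R)-7-hydroxy-3-(5-hydroxy-2,2-dimethyl-2H-chromen-8-yl)-5-methoxy-3,4-dihydro-2H-chromene-8-carbaldehyde | COc1cc(O)c(C=O)c2c1C[C@H](c1ccc(O)c3c1OC(C)(C)C=C3)CO2 | target

**Totals**
Total step count: 13. Longest linear sequence: 10 steps (steps 4 to 13, from resorcinol through the ring B branch).

**Three steps most likely to fail, with fallbacks**

Step 10, the new aryl shift. The risks are low enantioselectivity, attack of the iodane on the electron-rich arenes, and partial enolisation of 19 before reduction. Fallback with known chemistry: setting out from 18, the same rearrangement is run with achiral PhI(OH)OTs in wet acetonitrile (the established Koser-type oxidative rearrangement of aryl alkenes), giving the racemic α-aryl aldehyde F1. F1 is reduced in the same flask with NaBH4 to the racemic phenol–alcohol F2. Mitsunobu closure as in step 11 gives the racemic chroman aldehyde F3, and preparative chiral-phase SFC of F3 delivers the (3R)-enantiomer, which is 21, where the route is rejoined.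

Step 8, the allyl–aryl coupling. The risks are lithiation of 5 between the two methoxy groups, loss of the very ionisable acetate 13, and branched coupling. Fallback: setting out from 10 and 11, an aqueous NH4Cl quench in place of Ac2O gives the allylic alcohol F4. F4 is condensed with unprotected 3,5-dimethoxyphenol 4 under Sc(OTf)3 (5 mol%) in CH2Cl2 at 0 °C. This is a dehydrative Friedel–Crafts allylation in which the phenol attacks the CH2 terminus of the aryl-stabilised allyl cation; it gives 17 directly after chromatographic removal of the para isomer and rejoins the route at 17 without 5 and 13 to 16.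

Step 13, the final dealkylation. The risk is that the acid-sensitive 2,2-dimethylchromene does not survive BCl3. Fallback: setting out from 22, MgI2 in Et2O/toluene at 60 °C removes only the methyl ether ortho to the formyl group (chelation-controlled) to give the 7-hydroxy MOM ether F5. 2 M HCl in MeOH/THF at 40 °C then cleaves the MOM acetal of F5 to give 23.

**Further compounds**
F1 | step 10 | racemic 3-(3-formyl-2-hydroxy-4,6-dimethoxyphenyl)-2-[4-(methoxymethoxy)-2-[(2-methylbut-3-yn-2-yl)oxy]phenyl]propanal | COc1cc(OC)c(C=O)c(O)c1CC(c1ccc(OCOC)cc1OC(C)(C)C#C)C=O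
F2 | step 10 | racemic 2-hydroxy-3-[3-hydroxy-2-[4-(methoxymethoxy)-2-[(2-methylbut-3-yn-2-yl)oxy]phenyl]propyl]-4,6-dimethoxybenzaldehyde | COc1cc(OC)c(C=O)c(O)c1CC(c1ccc(OCOC)cc1OC(C)(C)C#C)CO
F3 | step 10 | racemic 5,7-dimethoxy-3-[4-(methoxymethoxy)-2-[(2-methylbut-3-yn-2-yl)oxy]phenyl]-3,4-dihydro-2H-chromene-8-carbaldehyde | COc1cc(OC)c(C=O)c2c1CC(c1ccc(OCOC)cc1OC(C)(C)C#C)CO2
F4 | step 8 | 1-[4-(methoxymethoxy)-2-[(2-methylbut-3-yn-2-yl)oxy]phenyl]prop-2-en-1-ol (racemic) | C=CC(O)c1ccc(OCOC)cc1OC(C)(C)C#C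
F5 | step 13 | (3R)-7-hydroxy-5-methoxy-3-[5-(methoxymethoxy)-2,2-dimethyl-2H-chromen-8-yl]-3,4-dihydro-2H-chromene-8-carbaldehyde | COc1cc(O)c(C=O)c2c1C[C@H](c1ccc(OCOC)c3c1OC(C)(C)C=C3)CO2
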